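Remark on the chemistry: ring atoms carry the flavone numbers (O1, C2, C3, C4, C4a, C5–C8, C8a) from the first aromatic intermediate onward. Intermediates 9 and 14 are racemic and their stereocentres do not reach the target.

## Analysis of the target

Pollenitin 8-acetate (18) is a flavonol: a 4H-chromen-4-one in which the benzo ring A (C4a, C5, C6, C7, C8, C8a) is fused to the pyranone ring C (O1, C2, C3, C4), and C2 carries ring B, a 4-hydroxyphenyl group. It has no stereocentre, so the task is purely regiochemical: ring A is hexasubstituted, with OH at C5, H at C6, OMe at C7, OAc at C8 and the ring oxygen O1 at C8a, four oxygens in four different states on one benzene ring. The sensitive groups are three. The aryl acetate at O8 is lost to base, nucleophiles, fluoride and alcoholysis. The para pair O5/O8 is a hydroquinone when both are free and is oxidisable to the 5,8-quinone. The 5-hydroxy-4-keto unit allows 5,8-dioxygenated flavones to isomerise to the 5,6-series in hot strong acid by opening and reclosure of ring C. The difficulty is twofold: an arene must be made with oxygen on C5, C7, C8 and C8a and carbon on C4a, and O8 must be told apart from O5, O3 and O4' so that it alone is acetylated, late. The plan rests on the edge C5–C6–C7–C8 of ring A, which carries O, H, OMe, O in the same order in which the four carbons of methyl tetronate (1) carry carbonyl oxygen, hydrogen, methoxy group and ring oxygen. The remaining ring A atoms, C4a with its acyl group and C8a with a heteroatom, are then the two carbons of an acyl alkyne, so ring A can be assembled by cycloaddition of a tetronate-derived furan to an ynone instead of by substitution of a preformed benzene.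

## Retrosynthetic reasoning

18 from 17: the two benzyl–oxygen bonds at O3 and O4' are cut last. Benzyl is chosen because hydrogenolysis is neutral and is then the only reaction the acetate ever meets. The forward step must cleave both ethers in 3-(benzyloxy)-2-[4-(benzyloxy)phenyl]-5-hydroxy-7-methoxy-4-oxo-4H-chromen-8-yl acetate (17) without touching the ester or the C2=C3 bond.

17 from 16: the acetyl–O8 bond is cut. In the 5,8-diol 16 the only competing hydroxyl is 5-OH, which is held in a hydrogen bond to the C4 carbonyl and is a poor nucleophile, so O5 needs no protecting group. The forward step is a mono-acetylation with a small excess of acylating agent.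

16 from 15: both silicon–oxygen bonds (O5 and O8) are cut together. The forward step is a buffered fluoride desilylation of the bis-silyl flavone 15.

15 from 14: ring C is opened at O1–C8a, not at the classical O1–C2 bond. A dehydrative closure of an ortho-hydroxy diketone would have two ortho oxygens (at C5 and at C8a) to choose from and would need acid, the conditions under which the 5,8/5,6 isomerisation runs. Cutting O1–C8a leaves the bromo diketone 14, in which bromine decides that C8a and no other carbon receives O1. The forward step is a copper-catalysed O-arylation of the diketone enol at a hindered C–Br bond.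

14 from 11 and 12: the C2–C3 bond is cut, giving the enolate 13 of the α-benzyloxy ketone 11 and 4-(benzyloxy)benzoyl chloride (12). This brings in ring B and C2 convergently, and because O3 is already on the ketone no late oxidation at C3 is needed. The forward step must acylate at carbon, not at oxygen.

11 from 10: the silicon–O8 bond is cut, so that the free phenol of 10 is masked and the CH2 group is the only acidic site left for the enolate step.

10 from 2 and 8 (through 9): the two ring A bonds C4a–C5 and C8–C8a are cut. This is the disconnection that turns a furan into a benzene: the silyloxyfuran 2 supplies C5–C8 with their substituents and the bromo ynone 8 supplies C4a and C8a. The forward step must give the oxygen-bridged adduct 9 in the right orientation, and 9 must open toward the silyloxy carbon so that the old furan oxygen stays on C8 as a free phenol and O5 stays silylated. The two para oxygens are thus differentiated by mechanism, and bromine arrives on C8a.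

2 from 1: the silicon–oxygen bond is cut. The forward step is enolisation of the lactone CH2 and O-silylation of the dienolate.

8 from 7, 7 from 4 and 5 (through 6), 4 from 3: the C–Br bond is traced back to a C–Si bond, and the acyl–alkynyl bond to a Weinreb amide 4 and the lithium acetylide 6 of trimethylsilylacetylene (5). A direct palladium/copper coupling of 5 with benzyloxyacetyl chloride (3) in the presence of a trialkylamine was set aside, because alkoxyacetyl chlorides are dehydrochlorinated to ketenes by such amines. The amide route costs one step and removes that risk.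

## Alternatives that were turned down

Alternative 1: Ring C is cut at C3–C4 and O1–C2. Ring A arrives as the benzodioxinone A2, which already carries 5-OBn, 7-OMe and 8-OAc, and ring B with C2 and C3 as the enol silane A3.
- Forward key step: irradiation makes A2 extrude its acetal carbonyl component to give a quinoketene. The nucleophilic carbon of A3 adds to the ketene carbon (C3–C4), the phenolic oxygen closes onto C2, and acid work-up eliminates the silanol to give the tris-benzyl flavone A1.
- For: it is convergent, it closes ring C in one neutral step with the acetate in place, and A1 is a single hydrogenolysis away from the target. On end-game length it is clearly stronger than the chosen route, which needs a copper closure and a selective acetylation.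
- Against: A2 is a hexasubstituted salicylate, so the whole problem of ring A (oxygen on four carbons, O8 different from O5 and O1) is only moved into a long linear preparation of the starting material. The acetate in A2 sits next to the oxygen that becomes O1, so acyl transfer between these neighbours can compete once that oxygen is unmasked. Aryl acetates rearrange under the ultraviolet light the step needs. A1 is a 3-benzyloxyflavone that absorbs the same light and can abstract a benzylic hydrogen with its excited C4 carbonyl. The nucleophile A3 is an alkoxy-substituted, trisubstituted enol ether, which is a hindered partner for a short-lived ketene.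
- Comparison: the chosen strategy gives up the elegant ring C closure and in return makes the hexasubstituted ring A in one step from a C4 lactone and a C4 ynone, with the oxygens differentiated and no photochemistry on an aryl ester.

Alternative 2: Ring C is cut at C3–C4. The precursor is the ether-linked dialdehyde A5, in which O1–C2 was made earlier.
- Forward key step: a triazolium-derived N-heterocyclic carbene converts the aromatic aldehyde into an acyl anion equivalent that adds to the aliphatic aldehyde, closing the six-membered ring as the trans dihydroflavonol A4.
- For: the conditions are mild and organocatalytic, O3 arrives from the aldehyde oxygen, and the intramolecular crossed benzoin is an established route to chromanones. On mildness of the ring C closure it is as strong as the chosen route.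
- Against: both stereocentres of A4 are erased by the dehydrogenation that must follow, so the control is wasted and a step is added. The carbene must choose the hindered, electron-rich, doubly ortho-substituted benzaldehyde over an unhindered aldehyde. If it adds to the aliphatic aldehyde, the resulting acyl anion equivalent has an aryloxide leaving group on the neighbouring carbon and can expel it, cutting O1–C2. That aldehyde is also highly enolisable. Most seriously, ring A of A4 carries three methyl ethers: the 5-OMe can be removed by a chelating Lewis acid, but nothing distinguishes 8-OMe from 7-OMe, so the differentiation of O8 is not solved at all.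
- Comparison: after the key step, oxidation, two selective demethylations, acetylation and debenzylation would still be needed. The chosen strategy solves the ring A problem that this route leaves open, since O7 comes in as the tetronate methyl ether and O8 as a free phenol.

Alternative 3: Ring A is cut at C4a–C5. The precursor is the 4-acetoxy-4-pyranonylcyclobutenone A7, made by adding a metallated pyranone that carries ring B to a monosubstituted cyclobutenedione and acetylating the alkoxide.
- Forward key step: heating opens the four-membered ring of A7 to a dienylketene. The ketene carbon bonds to the pyranone CH in a six-electron electrocyclisation, and tautomerisation gives A6, with free 5-OH para to an intact 8-OAc.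
- For: like the chosen route it builds ring A by benzannulation and differentiates O5 from O8 by construction, and it does so in their final states. A6 is the same compound as 17 of the chosen route, reached without a hydroquinone, a selective acetylation or a copper step. On the end game and on the O5/O8 problem it is stronger.
- Against: the cost is paid at the front. The 3-benzyloxy-2-aryl-4-pyranone must be built in several steps and then metallated at the carbon next to its ring oxygen, on a ring that is itself a Michael acceptor and opens with strong bases. The cyclobutenedione with hydrogen on one ring carbon is not a commodity. The electrocyclisation must engage a cross-conjugated pyranone double bond rather than a simple arene.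
- Comparison: Alternative 3 can be tested only after two multi-step fragments are in hand, and its total count is likely higher. The chosen strategy offers fragments that are two and four steps from catalogue compounds, so its one uncertain step can be tested at once, and the end game uses standard flavonoid operations.

Key step: step 5

## Route

Step 1
Reactants: 1 methyl tetronate (4-methoxyfuran-2(5H)-one)
Product: 2 tert-butyl[(4-methoxyfuran-2-yl)oxy]dimethylsilane
Conditions: t-BuMe2SiOSO2CF3, Et3N, CH2Cl2, 0 °C → rt; product kept dry and used promptly
Reagents that add atoms: tert-butyldimethylsilyl trifluoromethanesulfonate, CC(C)(C)[Si](C)(C)OS(=O)(=O)C(F)(F)F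
Why: Soft enolisation of the butenolide CH2 next to the ring oxygen and O-silylation of the dienolate gives the aromatic 2-silyloxyfuran; silyl dienol ether formation from tetronates and butenolides is routine.

Step 2
Reactants: 3 benzyloxyacetyl chloride
Product: 4 2-(benzyloxy)-N-methoxy-N-methylacetamide
Conditions: MeNH(OMe)·HCl, pyridine, CH2Cl2, 0 °C → rt
Reagents that add atoms: N,O-dimethylhydroxylamine hydrochloride, CNOC.Cl
Why: Acylation of the hydroxylamine gives the Weinreb amide; pyridine is used instead of a trialkylamine so that the alkoxyacetyl chloride is not dehydrochlorinated to a ketene.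

Step 3
Reactants: 5 trimethylsilylacetylene; 4 2-(benzyloxy)-N-methoxy-N-methylacetamide
Product: 7 1-(benzyloxy)-4-(trimethylsilyl)but-3-yn-2-one, via lithium (trimethylsilyl)acetylide 6 (not isolated)
Conditions: n-BuLi, THF, −78 °C; then 4, −78 → 0 °C; aq. NH4Cl
Reagents that add atoms: none
Why: Weinreb ketone synthesis: the lithium acetylide adds once to the amide, the chelated tetrahedral intermediate holds until work-up, and the ynone is released without over-addition.

Step 4
Reactants: 7 1-(benzyloxy)-4-(trimethylsilyl)but-3-yn-2-one
Product: 8 1-(benzyloxy)-4-bromobut-3-yn-2-one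
Conditions: N-bromosuccinimide, AgNO3 (10 mol%), acetone, rt, dark; used without storage
Reagents that add atoms: N-bromosuccinimide, O=C1CCC(=O)N1Br
Why: Silver-catalysed bromodesilylation of an alkynylsilane, a standard way to 1-bromoalkynes that tolerates the ketone and the benzyl ether.

Step 5
Reactants: 2 tert-butyl[(4-methoxyfuran-2-yl)oxy]dimethylsilane; 8 1-(benzyloxy)-4-bromobut-3-yn-2-one
Product: 10 2-(benzyloxy)-1-[2-bromo-6-(tert-butyldimethylsilyloxy)-3-hydroxy-4-methoxyphenyl]ethan-1-one, via 7-oxanorbornadiene cycloadduct 9 (not isolated)
Conditions: PhMe, 25 → 70 °C, Ar, dark, no Lewis acid, 1.5 equiv of 2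
Reagents that add atoms: none
Why: Furan 2 is a cyclic 1,3-dioxygenated diene and ynone 8 an electron-poor alkyne, so a normal-demand, strongly asynchronous [4+2] cycloaddition is expected: the furan CH next to the ring oxygen, made nucleophilic by both the 2-silyloxy and the 4-methoxy group, bonds to the bromine-bearing beta carbon of the ynone (C8–C8a) and the silyloxy carbon bonds to the alpha carbon (C4a–C5), which closes ring A as the six-membered carbocycle of the oxygen-bridged adduct 9 in one intermolecular cycloaddition. In 9 the bridge C–O bond at the silyloxy carbon ionises, because the resulting cation is spread over C5 and C7 and is stabilised by both the silyloxy and the methoxy group, whereas opening at the other bridgehead would put charge on the acyl-bearing carbon; loss of the former bridgehead proton (or a hydride shift followed by enolisation) then aromatises the ring. The furan oxygen therefore stays on C8 as a free phenol while O5 keeps its silyl group, so the two para oxygens leave the step differentiated, and bromine marks C8a. The closest known reactions are the Diels–Alder additions of furans to 3-bromopropiolates and the conversion of 2-alkoxy- and 2-silyloxyfuran–alkyne adducts into 4-oxygenated phenols; this particular pair of partners has not been tried. The two bridgehead stereocentres of 9 are tied to each other by the bridge and both vanish on aromatisation, so no stereocontrol is needed. The step needs orientation and chemoselectivity: orientation follows from the matched polarity of the doubly activated furan CH and the ynone beta carbon, and a non-polar solvent without Lewis acid or fluoride favours ring closure over vinylogous Michael addition with expulsion of bromide.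

Step 6
Reactants: 10 2-(benzyloxy)-1-[2-bromo-6-(tert-butyldimethylsilyloxy)-3-hydroxy-4-methoxyphenyl]ethan-1-one
Product: 11 2-(benzyloxy)-1-[2-bromo-3,6-bis(tert-butyldimethylsilyloxy)-4-methoxyphenyl]ethan-1-one
Conditions: t-BuMe2SiCl, imidazole, DMF, rt
Reagents that add atoms: tert-butyldimethylsilyl chloride, CC(C)(C)[Si](C)(C)Cl
Why: Standard silylation of a phenol; with O8 masked the CH2 group is the only acidic site for the next step, and both ring A oxygens can later be freed by one reagent.

Step 7
Reactants: 11 2-(benzyloxy)-1-[2-bromo-3,6-bis(tert-butyldimethylsilyloxy)-4-methoxyphenyl]ethan-1-one; 12 4-(benzyloxy)benzoyl chloride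
Product: 14 2-(benzyloxy)-1-[4-(benzyloxy)phenyl]-3-[2-bromo-3,6-bis(tert-butyldimethylsilyloxy)-4-methoxyphenyl]propane-1,3-dione, via lithium enolate 13 (not isolated)
Conditions: LiN(SiMe3)2 (2.2 equiv), THF, −78 °C; then 12, −78 → −20 °C; aq. NH4Cl
Reagents that add atoms: none
Why: Claisen-type C-acylation of a lithium ketone enolate by an aroyl chloride, the usual direct route to 1,3-diketones; the second equivalent of base deprotonates the more acidic product, and the low temperature keeps the O5 silyl group from migrating to the enolate oxygen.

Step 8
Reactants: 14 2-(benzyloxy)-1-[4-(benzyloxy)phenyl]-3-[2-bromo-3,6-bis(tert-butyldimethylsilyloxy)-4-methoxyphenyl]propane-1,3-dione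
Product: 15 3-(benzyloxy)-2-[4-(benzyloxy)phenyl]-5,8-bis(tert-butyldimethylsilyloxy)-7-methoxy-4H-chromen-4-one
Conditions: CuI (20 mol%), 1,10-phenanthroline (40 mol%), K3PO4 (2 equiv), PhMe, 100 °C, Ar
Reagents that add atoms: none
Why: Intramolecular Ullmann-type O-arylation of a 1,3-diketone enolate by an ortho-bromoaryl ketone, a known entry to chromones and flavones; only the enol oxygen of the C2 carbonyl can reach C8a (six-membered ring), the ortho carbonyl assists the substitution, and the non-polar, anhydrous medium spares the aryl silyl ethers.

Step 9
Reactants: 15 3-(benzyloxy)-2-[4-(benzyloxy)phenyl]-5,8-bis(tert-butyldimethylsilyloxy)-7-methoxy-4H-chromen-4-one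
Product: 16 3-(benzyloxy)-2-[4-(benzyloxy)phenyl]-5,8-dihydroxy-7-methoxy-4H-chromen-4-one
Conditions: Bu4NF, AcOH, THF, 0 °C, degassed, Ar
Reagents that add atoms: none
Why: Fluoride cleaves both aryl silyl ethers; the acetic acid buffer keeps the hydroquinone protonated and the exclusion of air keeps it from oxidising to the 5,8-quinone.

Step 10
Reactants: 16 3-(benzyloxy)-2-[4-(benzyloxy)phenyl]-5,8-dihydroxy-7-methoxy-4H-chromen-4-one
Product: 17 3-(benzyloxy)-2-[4-(benzyloxy)phenyl]-5-hydroxy-7-methoxy-4-oxo-4H-chromen-8-yl acetate
Conditions: Ac2O (1.05 equiv), pyridine, CH2Cl2, 0 °C, Ar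
Reagents that add atoms: acetic anhydride, CC(=O)OC(C)=O
Why: Selective O-acetylation: 5-OH is locked in a hydrogen bond to the C4 carbonyl and is acylated far more slowly than a free phenol, so with about one equivalent of anhydride only 8-OH should react; O3 and O4' are benzylated.

Step 11
Reactants: 17 3-(benzyloxy)-2-[4-(benzyloxy)phenyl]-5-hydroxy-7-methoxy-4-oxo-4H-chromen-8-yl acetate
Product: 18 pollenitin 8-acetate (3,5-dihydroxy-2-(4-hydroxyphenyl)-7-methoxy-4-oxo-4H-chromen-8-yl acetate)
Conditions: H2 (1 atm), 10% Pd/C, EtOAc, rt
Reagents that add atoms: none
Why: Hydrogenolysis of the two benzyl ethers under neutral, alcohol-free conditions; the aryl acetate and the tetrasubstituted C2=C3 bond of the chromenone are expected to be inert, and the acetate has no free neighbouring hydroxyl to migrate to.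

## Compound list

1 | methyl tetronate (4-methoxyfuran-2(5H)-one) | COC1=CC(=O)OC1 | starting material
2 | tert-butyl[(4-methoxyfuran-2-yl)oxy]dimethylsilane | COc1coc(O[Si](C)(C)C(C)(C)C)c1 | intermediate
3 | benzyloxyacetyl chloride | O=C(Cl)COCc1ccccc1 | starting material
4 | 2-(benzyloxy)-N-methoxy-N-methylacetamide | CON(C)C(=O)COCc1ccccc1 | intermediate
5 | trimethylsilylacetylene | C#C[Si](C)(C)C | starting material
6 | lithium (trimethylsilyl)acetylide, formed in the flask | [Li]C#C[Si](C)(C)C | intermediate
7 | 1-(benzyloxy)-4-(trimethylsilyl)but-3-yn-2-one | C[Si](C)(C)C#CC(=O)COCc1ccccc1 | intermediate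
8 | 1-(benzyloxy)-4-bromobut-3-yn-2-one | BrC#CC(=O)COCc1ccccc1 | intermediate
9 | rac-2-(benzyloxy)-1-[3-bromo-1-(tert-butyldimethylsilyloxy)-5-methoxy-7-oxabicyclo[2.2.1]hepta-2,5-dien-2-yl]ethan-1-one, formed in the flask, one enantiomer drawn | COC1=C[C@]2(O[Si](C)(C)C(C)(C)C)O[C@H]1C(Br)=C2C(=O)COCc1ccccc1 | intermediate
10 | 2-(benzyloxy)-1-[2-bromo-6-(tert-butyldimethylsilyloxy)-3-hydroxy-4-methoxyphenyl]ethan-1-one | COc1cc(O[Si](C)(C)C(C)(C)C)c(C(=O)COCc2ccccc2)c(Br)c1O | intermediate
11 | 2-(benzyloxy)-1-[2-bromo-3,6-bis(tert-butyldimethylsilyloxy)-4-methoxyphenyl]ethan-1-one | COc1cc(O[Si](C)(C)C(C)(C)C)c(C(=O)COCc2ccccc2)c(Br)c1O[Si](C)(C)C(C)(C)C | intermediate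
12 | 4-(benzyloxy)benzoyl chloride | O=C(Cl)c1ccc(OCc2ccccc2)cc1 | starting material
13 | lithium (Z)-2-(benzyloxy)-1-[2-bromo-3,6-bis(tert-butyldimethylsilyloxy)-4-methoxyphenyl]ethen-1-olate, formed in the flask | [Li]O/C(=C\OCc1ccccc1)c1c(Br)c(O[Si](C)(C)C(C)(C)C)c(OC)cc1O[Si](C)(C)C(C)(C)C | intermediate
14 | 2-(benzyloxy)-1-[4-(benzyloxy)phenyl]-3-[2-bromo-3,6-bis(tert-butyldimethylsilyloxy)-4-methoxyphenyl]propane-1,3-dione, racemic at the enolisable C2, diketo form drawn | COc1cc(O[Si](C)(C)C(C)(C)C)c(C(=O)C(OCc2ccccc2)C(=O)c2ccc(OCc3ccccc3)cc2)c(Br)c1O[Si](C)(C)C(C)(C)C | intermediate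
15 | 3-(benzyloxy)-2-[4-(benzyloxy)phenyl]-5,8-bis(tert-butyldimethylsilyloxy)-7-methoxy-4H-chromen-4-one | COc1cc(O[Si](C)(C)C(C)(C)C)c2c(=O)c(OCc3ccccc3)c(-c3ccc(OCc4ccccc4)cc3)oc2c1O[Si](C)(C)C(C)(C)C | intermediate
16 | 3-(benzyloxy)-2-[4-(benzyloxy)phenyl]-5,8-dihydroxy-7-methoxy-4H-chromen-4-one | COc1cc(O)c2c(=O)c(OCc3ccccc3)c(-c3ccc(OCc4ccccc4)cc3)oc2c1O | intermediate
17 | 3-(benzyloxy)-2-[4-(benzyloxy)phenyl]-5-hydroxy-7-methoxy-4-oxo-4H-chromen-8-yl acetate | COc1cc(O)c2c(=O)c(OCc3ccccc3)c(-c3ccc(OCc4ccccc4)cc3)oc2c1OC(C)=O | intermediate
18 | pollenitin 8-acetate (3,5-dihydroxy-2-(4-hydroxyphenyl)-7-methoxy-4-oxo-4H-chromen-8-yl acetate) | COc1cc(O)c2c(=O)c(O)c(-c3ccc(O)cc3)oc2c1OC(C)=O | target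

## Step count and risks

Total step count: 11. Longest linear sequence: 10 steps (steps 2, 3, 4, 5, 6, 7, 8, 9, 10, 11, from benzyloxyacetyl chloride 3). The furan branch joins after one step.

Steps least certain to work:

Step 5 (key step). The most likely failure is vinylogous Michael addition of the furan CH to the bromine-bearing alkyne carbon followed by loss of bromide, which alkynylates the butenolide instead of closing the ring. Polymerisation of the bromo ynone on heating is the second concern, and loss of the silyl group during bridge opening would erase the O5/O8 differentiation. The fallback sets out from 2 and 7 and uses a dienophile with no leaving group on the beta carbon. Heating 2 with the silyl ynone 7 (PhMe, 80–110 °C) should give the bridged adduct rac-2-(benzyloxy)-1-[1-(tert-butyldimethylsilyloxy)-5-methoxy-3-(trimethylsilyl)-7-oxabicyclo[2.2.1]hepta-2,5-dien-2-yl]ethan-1-one F1. This should open in the same sense to the arylsilane 2-(benzyloxy)-1-[6-(tert-butyldimethylsilyloxy)-3-hydroxy-4-methoxy-2-(trimethylsilyl)phenyl]ethan-1-one F2. N-Bromosuccinimide (MeCN, 0 °C) then replaces silicon by bromine at C8a by ipso substitution, which the beta-silicon effect and the ortho hydroxyl favour, while C6 is shielded between the methoxy and the bulky silyloxy group. The route is rejoined at 10.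

Step 8. The most likely failure is slow insertion of copper into a C–Br bond flanked by the acyl group and a silyloxy group. Base-induced desilylation, retro-Claisen cleavage of the 2-alkoxy-1,3-diketone or protodebromination could then overtake ring closure. The fallback sets out from 14 and uses the para relation of O5 and O8 to make C8a electrophilic without a metal. Bu4NF/AcOH frees the hydroquinone 2-(benzyloxy)-1-[4-(benzyloxy)phenyl]-3-(2-bromo-3,6-dihydroxy-4-methoxyphenyl)propane-1,3-dione F3. Ag2O (CH2Cl2, rt) oxidises it to the bromoquinone 2-(benzyloxy)-1-[4-(benzyloxy)phenyl]-3-(2-bromo-4-methoxy-3,6-dioxocyclohexa-1,4-dien-1-yl)propane-1,3-dione F4. Et3N then lets the diketone enol oxygen add to the bromine-bearing quinone carbon and expel bromide, giving 3-(benzyloxy)-2-[4-(benzyloxy)phenyl]-7-methoxy-4H-chromene-4,5,8-trione F5. Reduction with aqueous Na2S2O4 returns the route at 16.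

Step 7. The most likely failure is acylation of the enolate at oxygen, giving an enol ester. The other risk is migration of the O5 silyl group to the enolate oxygen, which frees a phenoxide that is aroylated instead. The fallback sets out from 11 and forms the C2–C3 bond by an aldol addition, where only carbon can react. The boron enolate of 11 (Bu2BOTf, i-Pr2NEt, CH2Cl2, −78 °C) is added to commercial 4-(benzyloxy)benzaldehyde (SMILES O=Cc1ccc(OCc2ccccc2)cc1). This should give 2-(benzyloxy)-3-[4-(benzyloxy)phenyl]-1-[2-bromo-3,6-bis(tert-butyldimethylsilyloxy)-4-methoxyphenyl]-3-hydroxypropan-1-one F6 as a mixture of diastereomers. Oxidation with Dess–Martin periodinane erases both centres and returns the route at 14.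

Step 10. The most likely failure is over-acetylation at O5 once 8-OH, which is hindered by its two ortho substituents, reacts slowly enough to need forcing. Air oxidation of the hydroquinone before it is acylated is the other risk. The fallback sets out from 16 and masks O5 as a boron chelate. BF3·OEt2 (CH2Cl2, rt) should give the difluoroboron chelate of 16 across O5 and the C4 carbonyl oxygen F7. Ac2O/pyridine with a little 4-(dimethylamino)pyridine then acetylates the only free hydroxyl to give the 8-acetate of that chelate F8. Mild hydrolysis of the chelate (aqueous THF, 50 °C) returns the route at 17.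

## Further compounds

F1 | step 5 | rac-2-(benzyloxy)-1-[1-(tert-butyldimethylsilyloxy)-5-methoxy-3-(trimethylsilyl)-7-oxabicyclo[2.2.1]hepta-2,5-dien-2-yl]ethan-1-one, one enantiomer drawn | COC1=C[C@]2(O[Si](C)(C)C(C)(C)C)O[C@H]1C([Si](C)(C)C)=C2C(=O)COCc1ccccc1
F2 | step 5 | 2-(benzyloxy)-1-[6-(tert-butyldimethylsilyloxy)-3-hydroxy-4-methoxy-2-(trimethylsilyl)phenyl]ethan-1-one | COc1cc(O[Si](C)(C)C(C)(C)C)c(C(=O)COCc2ccccc2)c([Si](C)(C)C)c1O
F3 | step 8 | 2-(benzyloxy)-1-[4-(benzyloxy)phenyl]-3-(2-bromo-3,6-dihydroxy-4-methoxyphenyl)propane-1,3-dione, racemic at the enolisable C2 | COc1cc(O)c(C(=O)C(OCc2ccccc2)C(=O)c2ccc(OCc3ccccc3)cc2)c(Br)c1O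
F4 | step 8 | 2-(benzyloxy)-1-[4-(benzyloxy)phenyl]-3-(2-bromo-4-methoxy-3,6-dioxocyclohexa-1,4-dien-1-yl)propane-1,3-dione, racemic at the enolisable C2 | COC1=CC(=O)C(C(=O)C(OCc2ccccc2)C(=O)c2ccc(OCc3ccccc3)cc2)=C(Br)C1=O
F5 | step 8 | 3-(benzyloxy)-2-[4-(benzyloxy)phenyl]-7-methoxy-4H-chromene-4,5,8-trione | COC1=CC(=O)C2=C(OC(c3ccc(OCc4ccccc4)cc3)=C(OCc3ccccc3)C2=O)C1=O
F6 | step 7 | 2-(benzyloxy)-3-[4-(benzyloxy)phenyl]-1-[2-bromo-3,6-bis(tert-butyldimethylsilyloxy)-4-methoxyphenyl]-3-hydroxypropan-1-one, mixture of diastereomers, both centres erased on oxidation | COc1cc(O[Si](C)(C)C(C)(C)C)c(C(=O)C(OCc2ccccc2)C(O)c2ccc(OCc3ccccc3)cc2)c(Br)c1O[Si](C)(C)C(C)(C)C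
F7 | step 10 | difluoroboron chelate of 16 across O5 and the C4 carbonyl oxygen | COc1cc2O[B-](F)(F)[O+]=C3C(OCc4ccccc4)=C(c4ccc(OCc5ccccc5)cc4)Oc(c1O)c23
F8 | step 10 | 8-acetate of the difluoroboron chelate F7 | COc1cc2O[B-](F)(F)[O+]=C3C(OCc4ccccc4)=C(c4ccc(OCc5ccccc5)cc4)Oc(c1OC(C)=O)c23
A1 | alternative 1 | 8-acetoxy-3,5,4'-tris(benzyloxy)-7-methoxyflavone | COc1cc(OCc2ccccc2)c2c(=O)c(OCc3ccccc3)c(-c3ccc(OCc4ccccc4)cc3)oc2c1OC(C)=O
A2 | alternative 1 | 5-(benzyloxy)-7-methoxy-2,2-dimethyl-4-oxo-4H-1,3-benzodioxin-8-yl acetate | COc1cc(OCc2ccccc2)c2C(=O)OC(C)(C)Oc2c1OC(C)=O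
A3 | alternative 1 | trimethyl{[(Z)-2-(benzyloxy)-1-[4-(benzyloxy)phenyl]ethenyl]oxy}silane | C[Si](C)(C)O/C(=C\OCc1ccccc1)c1ccc(OCc2ccccc2)cc1
A4 | alternative 2 | rac-trans-2-[4-(benzyloxy)phenyl]-3-hydroxy-5,7,8-trimethoxychroman-4-one, one enantiomer drawn | c1ccccc1COc1ccc(cc1)[C@@H]1[C@H](C(=O)c2c(OC)cc(OC)c(OC)c2O1)O
A5 | alternative 2 | rac-2-{1-[4-(benzyloxy)phenyl]-2-oxoethoxy}-3,4,6-trimethoxybenzaldehyde | O=CC(Oc1c(OC)c(OC)cc(OC)c1C=O)c1ccc(OCc2ccccc2)cc1
A6 | alternative 3 | 8-acetoxy-3,4'-bis(benzyloxy)-5-hydroxy-7-methoxyflavone (the same compound as 17) | COc1cc(O)c2c(=O)c(OCc3ccccc3)c(-c3ccc(OCc4ccccc4)cc3)oc2c1OC(C)=O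
A7 | alternative 3 | rac-1-{5-(benzyloxy)-6-[4-(benzyloxy)phenyl]-4-oxo-4H-pyran-2-yl}-2-methoxy-4-oxocyclobut-2-en-1-yl acetate | COC1=CC(=O)C1(OC(C)=O)c1cc(=O)c(OCc2ccccc2)c(-c2ccc(OCc3ccccc3)cc2)o1
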